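The numbers were drawn at random within sensible limits; what happens was integrated by code.

Late in this flask a feed of gas meets a drain through over-reaction, so I reckon from that late balance backwards.

    gas phase ⇌ dissolved gas, rate k1*(csat - [dissolved gas]) (k1 = 1.44 /s, csat = 0.14 mM)
    starting material + dissolved gas ⇌ target (K2 = 2900 /M, k2 = 13500 /M/s)
    dissolved gas + target → over-reacted product (k3 = 9830 /M/s)
    starting material → decomposition product (k4 = 9.95 × 10⁻⁴ /s)

starting material 2.0 mM; gas phase 0.14 mM (held); time 10 s

* target at 10 s, in percent of the starting material charged
* concentration of dissolved gas in solution at 1.0 s, in percent of saturation
* the change that raises the amount of target at 10 s, in percent of the starting material charged most ("none" if none brings more than 2 percentage points) (midnight / summer / none)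
* amount of target at 10 s, in percent of the starting material charged, after summer

- midnight: doubling the transfer coefficient of step 1, all else as stated
- summer: doubling the saturation concentration of gas phase, all else as stated

Binding is quick: its forward half-life for dissolved gas at the charge, 0.026 s, is short against the run. So c(target) sits at K2 times c(starting material) times c(dissolved gas), a pre-equilibrium. At the charge this holds 5.8 target per dissolved gas, so the solution fills with a soak time of 4.72 s, and I expect 19.1% of saturation at 1.0 s.

The run lasts 2.12 soak times, so I let feed equal drain late on. Each over-reacted product has taken two gases, which gives the drain number N = 11.1, the gas spending at saturation over the inflow into empty solution. With x as c(dissolved gas) over csat, N times x squared plus x equals one.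

The weak link is holding starting material at its charge, as the first x does. So I reforge it: the inflow over the run, less the gas in solution and with target's share added, halves into the starting material lost. Then I scale N by what remains.

| Flask | N | first x | c(starting material), 10 s | second x |
|---|---|---|---|---|
| as charged | 11.1 | 25.9% | 1.17 mM | 32.4% |
| midnight | 5.54 | 34.4% | 0.562 mM | 54.2% |
| summer | 22.2 | 19.1% | 0.241 mM | 45.3% |

I commit to target at 7.66%, at 6.18% after midnight and 4.43% after summer, so my choice is none.

The forecast gives 7.4%, 20.5%, none and 6.7%, on the ground that over-reaction “holds target at a low quasi-steady level”.

The flask gives 7.51%, 19.4%, none and 6.29%, with midnight at −0.35 percentage points and summer at −1.2 points.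

In this flask, by 1.00 s, binding has put 6.12% of the charge into target while dissolved gas stands at 0.0272 mM. In this flask, by 10.0 s, over-reaction has carried 31.3% of the charge into over-reacted product, and at 4.74 s target is made at 0.942 of its use. Scaled by the 60% of starting material left, N becomes 6.69, which gives 0.0447 mM of dissolved gas against 0.0468 mM in this flask. A second flask, charged with 5.0 mM of starting material, keeps 80% of it, so N is 22.1 and gives 0.0268 mM, and that flask holds 0.0277 mM.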